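# Total synthesis of herboxidiene

**Retrosynthetic overview**
1. Herboxidiene comes from saponification and desilylation of a Heck coupling product. The Heck joins a trisubstituted (E)-vinyl iodide on the tetrahydropyran (THP) to a terminal alkene that already carries the finished trans-epoxide, forming the central single bond of the E,E-diene.
2. The THP (the only ring formed by cyclisation, made first) comes from one Brown anti-crotylation of an iodo-methacrolein. That sets C2 and C3. Linear hydroformylation and a Wittig reaction add the chain, and a reversible oxa-Michael closes the all-equatorial ring, setting C6.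
3. The epoxy fragment's syn,syn triad comes from (Z)-crotylation of a silylated (R)-lactaldehyde. Cross-metathesis with an Evans-derived methallyl alcohol gives the E-trisubstituted alkene. Shi epoxidation then forms the epoxide, and CH2OH is converted to a vinyl group.

**Assumptions**
- (R)-Methyl lactate, (R)-4-benzyl-3-propionyloxazolidinone and the D-fructose-derived Shi ketone are commercial.
- The (R)-auxiliary is taken to give the (S)-alkylation product.
- The Shi ketone is taken to give the (R,R)-epoxide.
- The pinene antipode in each Brown reagent is chosen to give the stated isomer.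

## Route

**Step 1**
Reactants: 1 propargyl alcohol
Product: 2 (E)-3-iodo-2-methylprop-2-en-1-ol
Conditions: Me3Al, cat. Cp2ZrCl2, CH2Cl2, 0 °C to rt; then I2, THF, –30 °C
Reagents that add atoms: trimethylaluminium (C[Al](C)C); iodine (II)
Why: Negishi Zr-catalysed syn-carboalumination puts Me on the internal carbon, and iodinolysis with retention gives the (E)-vinyl iodide (Me cis to I).

**Step 2**
Reactants: 2
Product: 3 (E)-3-iodo-2-methylprop-2-enal
Conditions: MnO2, CH2Cl2, rt
Reagents that add atoms: none
Why: MnO2 oxidation of an allylic alcohol is mild and keeps the alkene geometry.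

**Step 3**
Reactants: 3
Product: 4 (1E,3S,4S)-1-iodo-2,4-dimethylhexa-1,5-dien-3-ol
Conditions: (E)-crotyl-B(Ipc)2 (from trans-2-butene, KOtBu/n-BuLi, Ipc2BOMe, BF3·OEt2), THF, –78 °C; then NaOH, H2O2
Reagents that add atoms: (E)-crotyl-diisopinocampheylborane, C/C=C/CB(C1CC2CC(C1C)C2(C)C)C1CC2CC(C1C)C2(C)C (pinene antipode chosen to give 3S,4S)
Why: Brown asymmetric (E)-crotylboration goes through a chair Zimmerman–Traxler transition state, so the E-crotyl gives the anti alcohol and the Ipc ligand sets the face. This fixes the future THP C2 and C3 as trans.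

**Step 4**
Reactants: 4
Product: 5 (4S,5S,6E)-5-hydroxy-7-iodo-4,6-dimethylhept-6-enal (exists mainly as the lactol)
Conditions: Rh(acac)(CO)2 (1 mol%), BIPHEPHOS (4 mol%), CO/H2 (1:1, 20 bar), toluene, 50 °C
Reagents that add atoms: carbon monoxide ([C-]#[O+])
Why: Linear-selective Rh hydroformylation converts only the monosubstituted vinyl group to CH2CH2CHO, and the trisubstituted vinyl iodide is inert. No stereocentre is formed; the lactol anomers converge in the next step.

**Step 5**
Reactants: 5
Product: 6 ethyl (2E,6S,7S,8E)-7-hydroxy-9-iodo-6,8-dimethylnona-2,8-dienoate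
Conditions: Ph3P=CHCO2Et, toluene, 80 °C
Reagents that add atoms: (carbethoxymethylene)triphenylphosphorane, CCOC(=O)C=P(c1ccccc1)(c1ccccc1)c1ccccc1
Why: The stabilised-ylide Wittig reaction of the open aldehyde form of the lactol gives the E-enoate (any cyclised 7 formed is carried forward).

**Step 6**
Reactants: 6
Product: 7 ethyl 2-[(2R,5S,6S)-6-[(1E)-1-iodoprop-1-en-2-yl]-5-methyloxan-2-yl]acetate
Conditions: t-BuOK (20 mol%), THF, –20 °C to 0 °C
Reagents that add atoms: none
Why: Reversible 6-exo intramolecular oxa-Michael addition is under thermodynamic control, so C6 is set cis to C2 with all three substituents equatorial.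

**Step 7**
Reactants: 8 methyl (2R)-2-hydroxypropanoate
Product: 9 methyl (2R)-2-[(tert-butyldimethylsilyl)oxy]propanoate
Conditions: TBSCl, imidazole, DMF, 0 °C to rt
Reagents that add atoms: tert-butyldimethylsilyl chloride (CC(C)(C)[Si](C)(C)Cl)
Why: Standard silylation keeps the lactate stereocentre, which becomes the future C-OH carbon of the side chain.

**Step 8**
Reactants: 9
Product: 10 (2R)-2-[(tert-butyldimethylsilyl)oxy]propanal
Conditions: DIBAL-H (1.05 equiv), CH2Cl2, –78 °C
Reagents that add atoms: none
Why: Partial ester reduction at low temperature gives the α-silyloxy aldehyde, which is used crude to avoid epimerisation.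

**Step 9**
Reactants: 10
Product: 11 (3S,4R,5R)-5-[(tert-butyldimethylsilyl)oxy]-3-methylhex-1-en-4-ol
Conditions: (Z)-crotyl-B(Ipc)2 (from cis-2-butene, KOtBu/n-BuLi, Ipc2BOMe, BF3·OEt2), THF, –78 °C; then NaOH, H2O2
Reagents that add atoms: (Z)-crotyl-diisopinocampheylborane, C/C=C\CB(C1CC2CC(C1C)C2(C)C)C1CC2CC(C1C)C2(C)C
Why: Brown (Z)-crotylboration goes through a chair transition state to the syn alcohol. The Ipc ligand, not the aldehyde's Felkin bias, dictates the face, which is the mismatched pairing and gives the syn,syn triad with the lactate carbon.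

**Step 10**
Reactants: 11
Product: 12 tert-butyl{[(2R,3R,4S)-3-methoxy-4-methylhex-5-en-2-yl]oxy}dimethylsilane
Conditions: Me3O+ BF4–, Proton-Sponge, CH2Cl2, rt
Reagents that add atoms: trimethyloxonium tetrafluoroborate (C[O+](C)C.F[B-](F)(F)F)
Why: Meerwein O-methylation under non-basic conditions avoids 1,2-silyl migration and retro-aldol-type problems, and no stereocentre is touched.

**Step 11**
Reactants: 13 (4R)-4-benzyl-3-propionyl-1,3-oxazolidin-2-one; 14 methallyl iodide
Product: 15 (4R)-4-benzyl-3-[(2S)-2,4-dimethylpent-4-enoyl]-1,3-oxazolidin-2-one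
Conditions: NaHMDS, THF, –78 °C; then 14, –78 °C to –40 °C
Reagents that add atoms: methallyl iodide (C=C(C)CI, listed as reactant 14)
Why: Evans alkylation of the Z-sodium enolate occurs on the face opposite the benzyl group, setting the methyl-bearing carbon (future C5′, S).

**Step 12**
Reactants: 15
Product: 16 (2S)-2,4-dimethylpent-4-en-1-ol
Conditions: LiBH4, Et2O, H2O (1 equiv), 0 °C
Reagents that add atoms: none
Why: Reductive removal of the auxiliary leaves the stereocentre untouched (the auxiliary is recovered).

**Step 13**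
Reactants: 12; 16
Product: 17 (2S,4E,6S,7R,8R)-8-[(tert-butyldimethylsilyl)oxy]-7-methoxy-2,4,6-trimethylnon-4-en-1-ol
Conditions: Hoveyda–Grubbs II (10 mol%), 1,4-benzoquinone (10 mol%), 16 (3 equiv), CH2Cl2, 40 °C
Reagents that add atoms: none
Why: Olefin cross-metathesis of a type I vinyl with a type III 2-methylallyl partner gives the thermodynamically favoured E-trisubstituted alkene (ethylene is lost) and joins the two chiral fragments without touching their stereocentres.

**Step 14**
Reactants: 17
Product: 18 (2S,4R,5R,6R,7R,8R)-8-[(tert-butyldimethylsilyl)oxy]-4,5-epoxy-7-methoxy-2,4,6-trimethylnonan-1-ol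
Conditions: Shi ketone (D-fructose derived, 0.3 equiv), Oxone, K2CO3, Bu4NHSO4, CH3CN/DMM/aq. Na2B4O7–EDTA, 0 °C (pH about 10.5)
Reagents that add atoms: Oxone (KHSO5, OOS(=O)(=O)[O-].[K+]) as the O-atom source
Why: Shi dioxirane epoxidation is catalyst-controlled and stereospecific, so the E-alkene gives the trans-(R,R)-trisubstituted epoxide.

**Step 15**
Reactants: 18
Product: 19 (2S,4R,5R,6R,7R,8R)-8-[(tert-butyldimethylsilyl)oxy]-4,5-epoxy-7-methoxy-2,4,6-trimethylnonanal
Conditions: Dess–Martin periodinane, NaHCO3, CH2Cl2, 0 °C to rt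
Reagents that add atoms: none
Why: Buffered DMP oxidation protects the acid-labile epoxide, and the aldehyde is used immediately to avoid epimerisation.

**Step 16**
Reactants: 19
Product: 20 (3S,5R,6R,7R,8R,9R)-9-[(tert-butyldimethylsilyl)oxy]-5,6-epoxy-8-methoxy-3,5,7-trimethyldec-1-ene
Conditions: Ph3PCH3Br, KOtBu, THF, 0 °C; then 19 at –78 °C to 0 °C
Reagents that add atoms: methylenetriphenylphosphorane (C=P(c1ccccc1)(c1ccccc1)c1ccccc1)
Why: Wittig methylenation gives the terminal alkene (the Heck partner) under short, cold conditions that limit epimerisation of the α-methyl centre.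

**Step 17**
Reactants: 7; 20
Product: 21, the TBS ether of herboxidiene ethyl ester (all stereocentres as in the target)
Conditions: Pd(OAc)2 (10 mol%), n-Bu4NCl, NaHCO3, DMF, 25–40 °C (Jeffery conditions)
Reagents that add atoms: none
Why: The Heck reaction proceeds by syn-carbopalladation and β-H elimination toward the CH2 end, giving the (E)-CH=CH of the diene, while the vinyl iodide geometry is retained for the trisubstituted alkene. The epoxide and silyl ether are untouched.

**Step 18**
Reactants: 21
Product: 22 herboxidiene ethyl ester (free secondary alcohol)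
Conditions: TBAF, AcOH (1:1), THF, 0 °C to rt
Reagents that add atoms: none
Why: Buffered fluoride removes the silyl group without opening the epoxide or epimerising the THP.

**Step 19**
Reactants: 22
Product: 23 herboxidiene
Conditions: LiOH·H2O, THF/MeOH/H2O, rt; then pH 5 phosphate work-up
Reagents that add atoms: water/hydroxide (O, from LiOH, [Li+].[OH-])
Why: Saponification of the unhindered ethyl ester leaves the hindered trisubstituted epoxide intact, and the carboxylate is not prone to retro-oxa-Michael epimerisation.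

## Compound list

| No. | Name | SMILES | Role |
|---|---|---|---|
| 1 | propargyl alcohol | C#CCO | starting material |
| 2 | (E)-3-iodo-2-methylprop-2-en-1-ol | I/C=C(\C)CO | intermediate |
| 3 | (E)-3-iodo-2-methylprop-2-enal | I/C=C(\C)C=O | intermediate |
| 4 | (1E,3S,4S)-1-iodo-2,4-dimethylhexa-1,5-dien-3-ol | I/C=C(\C)[C@@H](O)[C@@H](C)C=C | intermediate |
| 5 | (4S,5S,6E)-5-hydroxy-7-iodo-4,6-dimethylhept-6-enal | I/C=C(\C)[C@@H](O)[C@@H](C)CCC=O | intermediate |
| 6 | ethyl (2E,6S,7S,8E)-7-hydroxy-9-iodo-6,8-dimethylnona-2,8-dienoate | I/C=C(\C)[C@@H](O)[C@@H](C)CC/C=C/C(=O)OCC | intermediate |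
| 7 | ethyl 2-[(2R,5S,6S)-6-[(1E)-1-iodoprop-1-en-2-yl]-5-methyloxan-2-yl]acetate | I/C=C(\C)[C@H]1O[C@@H](CC(=O)OCC)CC[C@@H]1C | intermediate |
| 8 | methyl (2R)-2-hydroxypropanoate | C[C@@H](O)C(=O)OC | starting material |
| 9 | methyl (2R)-2-(TBSO)propanoate | C[C@@H](O[Si](C)(C)C(C)(C)C)C(=O)OC | intermediate |
| 10 | (2R)-2-(TBSO)propanal | C[C@@H](O[Si](C)(C)C(C)(C)C)C=O | intermediate |
| 11 | (3S,4R,5R)-5-(TBSO)-3-methylhex-1-en-4-ol | C=C[C@H](C)[C@@H](O)[C@@H](C)O[Si](C)(C)C(C)(C)C | intermediate |
| 12 | tert-butyl{[(2R,3R,4S)-3-methoxy-4-methylhex-5-en-2-yl]oxy}dimethylsilane | C=C[C@H](C)[C@@H](OC)[C@@H](C)O[Si](C)(C)C(C)(C)C | intermediate |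
| 13 | (4R)-4-benzyl-3-propionyl-1,3-oxazolidin-2-one | CCC(=O)N1[C@H](Cc2ccccc2)COC1=O | starting material |
| 14 | methallyl iodide | C=C(C)CI | starting material |
| 15 | (4R)-4-benzyl-3-[(2S)-2,4-dimethylpent-4-enoyl]oxazolidin-2-one | C=C(C)C[C@H](C)C(=O)N1[C@H](Cc2ccccc2)COC1=O | intermediate |
| 16 | (2S)-2,4-dimethylpent-4-en-1-ol | C=C(C)C[C@H](C)CO | intermediate |
| 17 | (2S,4E,6S,7R,8R)-8-(TBSO)-7-methoxy-2,4,6-trimethylnon-4-en-1-ol | OC[C@@H](C)C/C(C)=C/[C@H](C)[C@@H](OC)[C@@H](C)O[Si](C)(C)C(C)(C)C | intermediate |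
| 18 | (2S,4R,5R,6R,7R,8R)-8-(TBSO)-4,5-epoxy-7-methoxy-2,4,6-trimethylnonan-1-ol | CO[C@H]([C@@H](C)[C@H]1O[C@]1(C)C[C@H](C)CO)[C@@H](C)O[Si](C)(C)C(C)(C)C | intermediate |
| 19 | corresponding aldehyde of 18 | CO[C@H]([C@@H](C)[C@H]1O[C@]1(C)C[C@H](C)C=O)[C@@H](C)O[Si](C)(C)C(C)(C)C | intermediate |
| 20 | (3S,5R,6R,7R,8R,9R)-9-(TBSO)-5,6-epoxy-8-methoxy-3,5,7-trimethyldec-1-ene | CO[C@H]([C@@H](C)[C@H]1O[C@]1(C)C[C@H](C)C=C)[C@@H](C)O[Si](C)(C)C(C)(C)C | intermediate |
| 21 | TBS ether of herboxidiene ethyl ester | CO[C@H]([C@@H](C)[C@H]1O[C@]1(C)C[C@H](C)/C=C/C=C(\C)[C@H]1O[C@@H](CC(=O)OCC)CC[C@@H]1C)[C@@H](C)O[Si](C)(C)C(C)(C)C | intermediate |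
| 22 | herboxidiene ethyl ester | CO[C@H]([C@@H](C)[C@H]1O[C@]1(C)C[C@H](C)/C=C/C=C(\C)[C@H]1O[C@@H](CC(=O)OCC)CC[C@@H]1C)[C@@H](C)O | intermediate |
| 23 | herboxidiene | CO[C@H]([C@@H](C)[C@H]1O[C@]1(C)C[C@H](C)/C=C/C=C(\C)[C@H]1O[C@@H](CC(=O)O)CC[C@@H]1C)[C@@H](C)O | target |

## Totals
- Total step count: 19.
- Longest linear sequence: 11 steps (methyl (R)-lactate, steps 7–10 and 13–19). The THP branch is 9 steps to the target (steps 1–6 and 17–19).

**Three steps most likely to fail**
1. **Step 13 (cross-metathesis to the trisubstituted alkene).** The E/Z ratio and yield are uncertain with a hindered α-branched partner. Fallback: ozonolyse 12 to the aldehyde, do an E-selective HWE with triethyl 2-phosphonopropionate, reduce with DIBAL, make the allylic bromide, and Evans-alkylate the propionimide 13 with it. This delivers the same imide-alkene, which LiBH4 reduces to 17.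
2. **Step 9 (mismatched (Z)-crotylation).** The Felkin bias of the silyloxy aldehyde opposes the reagent, so the diastereoselectivity may be poor. Fallback: use the Felkin-matched (S)-lactate-derived aldehyde. This gives the C-OH epimer, which is carried through methylation, desilylation, Mitsunobu inversion with p-nitrobenzoic acid, hydrolysis and re-silylation.
3. **Step 4 (linear hydroformylation of the α-branched vinyl group).** Risks are alkene isomerisation, which would erode the C3 stereocentre, and Rh insertion into the vinyl iodide. Fallback: cross-metathesis of 4 with acrolein, then Stryker's Cu–H 1,4-reduction of the enal (with the OH protected as its TBS ether, then removed) to reach the same hydroxy aldehyde 5.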